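## Structural features

The target is a germacranolide: a ten-membered carbocycle (C1–C10) with an α-methylene-γ-butyrolactone fused trans across C6–C7 (O6–C12, exocyclic C11=C13). The carbocycle carries a C1 ketone next to a fully substituted C10 carbinol (methyl C14), a Z trisubstituted C4=C5 alkene (methyl C15) and an isovalerate on O8. C6, C7 and C8 are contiguous stereocentres: in the open-chain sense the C6 oxygen and the C7 branch are syn, and the C7 branch and the C8 oxygen are anti. C10 is separated from C8 by the C9 methylene, so the C8 and C10 oxygens are 1,3-related. The fragile groups are: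

- the α-methylene lactone, a Michael acceptor that must be made last;
- the C1/C10 α-ketol, open to acyloin shift under base;
- the allylic C6–O bond;
- the O8 ester, which can migrate once O6 or O12 is free;
- the C4=C5/C11=C13 1,5-diene.

The real difficulty is closing the medium ring around a Z alkene with four stereocentres and three differently dressed oxygens already in place. The ring closure exploits the 1,4-relation of C1 and O8 through C10 and C9. A five-membered C1–O8 lactone is a stored acyl donor that cannot enolise, because C10 bears no hydrogen, and its leaving group is the oxygen that later carries the ester. C2, next to C1, can carry a sulfonyl group that makes it the only carbon acid.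

## Logic of the disconnections

31 is traced to 28 by cutting the O6–C12 acyl bond and lowering C12 to the alcohol level, and 28 to 27 by cutting three O–Si bonds. The α-methylene lactone would not survive carbanions or radicals, so C12 travels as a silyl-protected allylic alcohol. The forward oxidation must choose the primary allylic alcohol over the secondary allylic C6 hydroxyl and leave the tertiary C10 hydroxyl alone.

27 goes back to 26 by replacing C2–H with C2–S, and 26 to 25 by cutting the O8–acyl bond. The sulfonyl group is the activator of the ring closure and O8 is its leaving group, so the ester can only come after the ring is formed. The forward steps need an acylation that spares the acidic β-keto sulfone and a desulfonylation that spares the α-silyloxy ketone.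

25 goes back to 24 by cutting C1–C2, which is the key disconnection. It opens the ten-membered ring to an acyclic chain on a five-membered lactone and removes no stereocentre of the target. The forward step needs a single acidic site, a single electrophile and cyclisation in preference to oligomerisation.

24 goes back to 23 by cutting two O–Si bonds, and 23 to 21 by cutting the O8–C1 lactone bond and the C8–H bond. The lactone is the natural result of reducing a C8 ketone that lies γ to the C1 ester. The C6 hydroxyl is deliberately left free in 21, so that a secondary carbinol steers hydride to C8 through a well-defined chair. The tertiary C10 hydroxyl alone would be an ambiguous director, because its chair must place either the methyl or the ester axial. The forward reduction must give the 6,8-anti diol and the lactonisation must form the five-membered ring only.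

21 goes back to 18 and 19 by cutting C9–C10. This is an aldol between a methyl ketone enol ether and the ketone of pyruvate, and it delivers C10, C14 and C1 in one step. Because C10 is remote from the other centres, the forward step needs catalyst control of the pyruvate face.

18 goes back through 16 and 15 to 14 by cutting the C8–C9 bond (methyl addition to an amide) and exchanging the auxiliary. The forward sequence must enolise only towards C9 and must not disturb the C7 methine, which is α to the ketone and allylic.

14 goes back to 12 and 6 by cutting C6–C7. An auxiliary-controlled syn aldol sets both centres at once and joins the two halves. It needs a Z enolate, 1,2-addition to the enal, and retention of the Z geometry.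

6 goes back through 5, 4 and 2 to 1 and 3 by cutting C2–S and the ring O–acyl bond. The Z geometry of C4=C5 is taken from the ring of 1 and is never formed by an olefination. The forward steps must not let a thiolate add reversibly to the unsaturated carbonyl.

12 goes back through 10, 9 and 8 to 7. The two carboxyl groups of the itaconate are already differentiated, so C12 is reduced and silylated and C8 is attached to the auxiliary. The β,γ-alkene must not move into conjugation.

## Other disconnections considered

Alternative 1: The cut is C3–C4.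
- Forward step: the seco compound A1 is a Z alkenyl iodide at C4 with a 1-substituted cyclopropanol at C1. With Pd(OAc)2, tricyclohexylphosphine and Cs2CO3, zerovalent palladium inserts into C4–I, the cyclopropanolate opens to a C3 palladium homoenolate, and reductive elimination closes the ring to A2.
- In its favour: the ketone appears in the same event and no activating group has to be removed. A2 already holds the lactone and the isovalerate, so only unmasking of the methylene and one desilylation remain. After ring closure it is shorter than the chosen plan and therefore better on that count. Transfer of alkene geometry from the iodide is the equal of taking it from a ring.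
- Against it: reductive elimination must pass through an eleven-membered palladacycle. β-Hydride elimination of the homoenolate to an enone is a ready escape. The thioether can bind palladium. Carbonate base meets a β-acyloxy-substituted chain. The cyclopropanol would have to be made from a C1 ester at a stage where no other ester or lactone is present, which pushes steps back into the early part.
- Comparison: the chosen closure is a polar addition–elimination pulled forward by enolate formation, whereas this one has no thermodynamic sink before the product. Overall step count would be similar.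

Alternative 2: The cut is C2–C3, with C5–C10 reconnected, so the ten-membered ring comes from a six-membered one.
- Forward step: the cis-1-vinyl-2-isopropenylcyclohexanol A3, with KH and 18-crown-6, undergoes anionic oxy-Cope rearrangement. The resulting enolate is hydroxylated in the flask by 2-(phenylsulfonyl)-3-phenyloxaziridine to give A4.
- In its favour: a pericyclic ring expansion avoids the entropic cost of medium-ring closure altogether. On the ring-forming event itself it is better than the chosen plan, and it needs no dilution.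
- Against it: A4 has the ketone at C10 and the hydroxyl at C1, the reverse of the target. Methyl addition to C10 would create the quaternary centre under conformational control of a flexible ring, which is not secured. Oxidation at C1 and exchange of the C8 ether for the ester must follow. The C4=C5 geometry depends on which of two chair arrangements the cis substrate adopts. A3, with five stereocentres on a cyclohexane including a tertiary carbinol, is no easier than the acyclic precursor of the chosen plan.
- Comparison: the chosen plan fixes C10 before ring closure by catalyst control and takes the alkene geometry from a lactone ring. Both plans leave the lactone to the end, which is a point of equality. The alternative needs more steps after its key step.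

Alternative 3: The cut is C1–C10.
- Forward step: the keto aldehyde A5 is treated with the aminoindanol-derived pentafluorophenyl triazolium tetrafluoroborate and triethylamine. The carbene converts the C1 aldehyde into a Breslow intermediate that adds to the C10 methyl ketone and gives A6.
- In its favour: it is the only plan that creates a target stereocentre and the ring together. A6 already has the α-ketol and the ester and needs no activating group, so only desilylation and lactonisation remain. In step economy and in directness of functional-group mapping it is better than the chosen plan.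
- Against it: crossed aldehyde–ketone benzoin closure is secure for five- and six-membered rings only. Over ten atoms it competes with homo-benzoin oligomers, with aldol reactions of two enolisable carbonyls under amine base, and with β-elimination of the C8 isovalerate from the β-acyloxy ketone. The catalyst would have to impose the C10 face against the preferences of the forming macrocycle.
- Comparison: the chosen plan sets C10 in an acyclic intermediate by a well-established reaction class and closes the ring with a built-in driving force. It pays for this with about three more steps.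

Key step: step 16

Remarks on the chemistry.
- Locants C1–C15 follow the germacrane numbering: C1 is the ketone carbon, C10 the carbinol carbon, C11–C13 the lactone carbons.
- The ring-closure precursor 24 and product 25 were checked centre by centre against the target. C6, C7, C8, C10 and the Z C4=C5 geometry map over unchanged, so the skeletons need no correction.
- The only design change is in protecting groups: the C6 oxygen is carried as a triethylsilyl ether, installed together with the one on C10, because the C6 hydroxyl is kept free to steer the C8 reduction.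
- Assumption: the C2 epimer drawn for 25 and 26 is arbitrary; C2 is cleared in step 18.

## Route

Step 1
Reactants: 1 4-methyl-5,6-dihydro-2H-pyran-2-one
Product: 2 (2Z)-5-hydroxy-N-methoxy-N,3-dimethylpent-2-enamide
Conditions: MeNH(OMe)·HCl, AlMe3, CH2Cl2, 0 °C to rt; aq. potassium sodium tartrate
Reagents that add atoms: N,O-dimethylhydroxylamine hydrochloride, CNOC.Cl
Why: Weinreb aminolysis of a lactone by the aluminium amide; the ring alkene becomes the Z alkene of the open chain, and the β,β-disubstituted acceptor resists conjugate addition.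

Step 2
Reactants: 2 hydroxy Weinreb amide; 3 benzenethiol
Product: 4 (2Z)-N-methoxy-N,3-dimethyl-5-(phenylsulfanyl)pent-2-enamide
Conditions: PPh3, DIAD, THF, 0 °C to rt
Reagents that add atoms: none
Why: Mitsunobu thioetherification of a primary alcohol with an acidic thiol; SN2 at the primary carbon should outrun relactonisation, and no free thiolate is present to isomerise the alkene.

Step 3
Reactants: 4 sulfide
Product: 5 (2Z)-N-methoxy-N,3-dimethyl-5-(phenylsulfonyl)pent-2-enamide
Conditions: (NH4)6Mo7O24·4H2O (cat.), 30% H2O2, EtOH, 0 °C to rt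
Reagents that add atoms: hydrogen peroxide, OO
Why: Molybdate-catalysed peroxide oxidation of a sulfide to the sulfone; the electron-poor conjugated alkene is not epoxidised under these conditions.

Step 4
Reactants: 5 sulfonyl Weinreb amide
Product: 6 (2Z)-3-methyl-5-(phenylsulfonyl)pent-2-enal
Conditions: i-Bu2AlH, THF, −78 °C; aq. potassium sodium tartrate
Reagents that add atoms: none
Why: Hydride reduction of a Weinreb amide; the chelated aluminium hemiaminal releases the aldehyde only on work-up, so over-reduction is avoided and the Z geometry is kept at low temperature.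

Step 5
Reactants: 7 monomethyl itaconate (4-methoxy-2-methylidene-4-oxobutanoic acid)
Product: 8 methyl 3-(hydroxymethyl)but-3-enoate
Conditions: BH3·SMe2, THF, −10 °C to rt; MeOH quench
Reagents that add atoms: none
Why: Chemoselective borane reduction of a carboxylic acid through its acyloxyborane in the presence of an ester; the electron-poor 1,1-disubstituted alkene hydroborates slowly at this temperature.

Step 6
Reactants: 8 hydroxy ester
Product: 9 methyl 3-({[tert-butyl(dimethyl)silyl]oxy}methyl)but-3-enoate
Conditions: TBSCl, imidazole, CH2Cl2, 0 °C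
Reagents that add atoms: tert-butyldimethylsilyl chloride, CC(C)(C)[Si](C)(C)Cl
Why: Silylation of a primary alcohol; immediate protection prevents closure to the five-membered lactone.

Step 7
Reactants: 9 silyloxy ester
Product: 10 3-({[tert-butyl(dimethyl)silyl]oxy}methyl)but-3-enoic acid
Conditions: LiOH, THF/H2O, 0 °C; then 1 M HCl to pH 4, 0 °C
Reagents that add atoms: lithium hydroxide, [Li+].[OH-]
Why: Ester saponification; at 0 °C hydroxide adds to the carbonyl faster than it deprotonates the α-carbon, and the carboxylate formed no longer isomerises into conjugation.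

Step 8
Reactants: 10 acid
Product: 12 (4S)-4-benzyl-3-[3-({[tert-butyl(dimethyl)silyl]oxy}methyl)but-3-enoyl]-1,3-oxazolidin-2-one, via mixed pivalic anhydride 11 (not isolated)
Conditions: PivCl, Et3N, THF, −20 °C; then (4S)-4-benzyl-1,3-oxazolidin-2-one, LiCl, −20 °C to rt
Reagents that add atoms: (4S)-4-benzyl-1,3-oxazolidin-2-one, O=C1N[C@@H](Cc2ccccc2)CO1; pivaloyl chloride, CC(C)(C)C(=O)Cl (its atoms stay in 11 only)
Why: N-acylation of the oxazolidinone through a mixed anhydride under mild amine/LiCl activation, chosen so that no strong base can move the β,γ-alkene.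

Step 9
Reactants: 12 imide; 6 Z enal sulfone
Product: 14 (4S)-4-benzyl-3-[(2S,3R,4Z)-2-(3-{[tert-butyl(dimethyl)silyl]oxy}prop-1-en-2-yl)-3-hydroxy-5-methyl-7-(phenylsulfonyl)hept-4-enoyl]-1,3-oxazolidin-2-one, via dibutylboron Z-enolate 13 (not isolated)
Conditions: Bu2BOTf, i-Pr2NEt, CH2Cl2, −78 to 0 °C; then 6, −78 to −20 °C; aq. KH2PO4/K2HPO4 (pH 7), MeOH, 30% H2O2, 0 °C
Reagents that add atoms: dibutylboryl trifluoromethanesulfonate, CCCCB(CCCC)OS(=O)(=O)C(F)(F)F (its boron and butyl groups stay in 13 only)
Why: Evans syn aldol: the Z boron enolate reacts at its α-carbon through a Zimmerman–Traxler chair on the face away from the benzyl group, which sets C7 and C6 (syn) in the sense required by the (4S)-auxiliary; the enal reacts 1,2 and keeps its Z geometry.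

Step 10
Reactants: 14 aldol adduct
Product: 15 (2S,3R,4Z)-2-(3-{[tert-butyl(dimethyl)silyl]oxy}prop-1-en-2-yl)-3-hydroxy-N-methoxy-N,5-dimethyl-7-(phenylsulfonyl)hept-4-enamide
Conditions: MeNH(OMe)·HCl, AlMe3, CH2Cl2, −20 to 0 °C; aq. potassium sodium tartrate
Reagents that add atoms: N,O-dimethylhydroxylamine hydrochloride, CNOC.Cl
Why: Transamidation of an aldol imide with the aluminium amide; the free C6 hydroxyl binds aluminium and directs attack to the exocyclic carbonyl, and the conditions are not basic enough to epimerise C7.

Step 11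
Reactants: 15 hydroxy Weinreb amide
Product: 16 (3S,4R,5Z)-3-(3-{[tert-butyl(dimethyl)silyl]oxy}prop-1-en-2-yl)-4-hydroxy-6-methyl-8-(phenylsulfonyl)oct-5-en-2-one
Conditions: MeMgBr (excess), THF, −20 to 0 °C; aq. NH4Cl
Reagents that add atoms: methylmagnesium bromide, C[Mg]Br
Why: Grignard addition to a Weinreb amide, which stops at the chelated tetrahedral stage; the neighbouring C6 magnesium alkoxide disfavours deprotonation at C7, and the sulfone is not metallated at this temperature.

Step 12
Reactants: 16 hydroxy methyl ketone
Product: 18 (3S,4R,5Z)-3-(3-{[tert-butyl(dimethyl)silyl]oxy}prop-1-en-2-yl)-6-methyl-8-(phenylsulfonyl)-2,4-bis[(trimethylsilyl)oxy]octa-1,5-diene, via C6 trimethylsilyl ether ketone 17 (not isolated)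
Conditions: TMSCl, Et3N, THF, 0 °C; then LiN(SiMe3)2, TMSCl, −78 °C
Reagents that add atoms: chlorotrimethylsilane, C[Si](C)(C)Cl
Why: O-silylation followed by kinetic enolisation with in-flask silyl trapping; the hindered amide base takes a methyl (C9) proton, because the C7 methine is shielded and held out of alignment with the carbonyl by allylic strain, and the sulfone is a weaker acid than the ketone.

Step 13
Reactants: 18 enol silyl ether; 19 methyl pyruvate
Product: 21 methyl (2R,5S,6R,7Z)-5-(3-{[tert-butyl(dimethyl)silyl]oxy}prop-1-en-2-yl)-2,6-dihydroxy-2,8-dimethyl-4-oxo-10-(phenylsulfonyl)dec-7-enoate, via bis(trimethylsilyl) aldol adduct 20 (not isolated)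
Conditions: Cu(OTf)2 (10 mol%), 2,2'-(propane-2,2-diyl)bis[(4R)-4-tert-butyl-4,5-dihydro-1,3-oxazole] (11 mol%), THF, −78 °C; then citric acid, MeOH, 0 °C
Reagents that add atoms: none
Why: Catalytic enantioselective Mukaiyama aldol to a pyruvate: the keto ester chelates divalent copper in a square-planar complex, the tert-butyl groups of the (R,R)-ligand cover the si face of the ketone, and the enol ether adds to the re face, which sets C10 as R under catalyst control and independently of the remote centres; mild acid then removes both trimethylsilyl groups.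

Step 14
Reactants: 21 dihydroxy keto ester
Product: 23 (3R,5R)-5-[(3S,4R,5Z)-2-({[tert-butyl(dimethyl)silyl]oxy}methyl)-4-hydroxy-6-methyl-8-(phenylsulfonyl)octa-1,5-dien-3-yl]-3-hydroxy-3-methyloxolan-2-one, via triol methyl ester 22 (not isolated)
Conditions: Me4NBH(OAc)3, MeCN/AcOH (1:1), −30 °C; then PPTS (cat.), CH2Cl2, rt
Reagents that add atoms: none
Why: Hydroxyl-directed Evans–Saksena reduction: the secondary C6 hydroxyl exchanges onto boron and delivers hydride to C8 through a chair with the C6 substituent equatorial, which sets the C8 hydroxyl anti to the C6 hydroxyl; the C8 hydroxyl then closes the five-membered lactone on the C1 ester, while the seven-membered alternative from O6 is not competitive.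

Step 15
Reactants: 23 lactone diol
Product: 24 (3R,5R)-5-[(3R,4R,5Z)-2-({[tert-butyl(dimethyl)silyl]oxy}methyl)-6-methyl-8-(phenylsulfonyl)-4-[(triethylsilyl)oxy]octa-1,5-dien-3-yl]-3-methyl-3-[(triethylsilyl)oxy]oxolan-2-one
Conditions: TESOTf, 2,6-lutidine, CH2Cl2, −78 to 0 °C
Reagents that add atoms: triethylsilyl trifluoromethanesulfonate, CC[Si](CC)(CC)OS(=O)(=O)C(F)(F)F
Why: Silyl triflate silylation, strong enough to cap the secondary allylic C6 and the hindered tertiary C10 hydroxyls in one operation; this removes every O–H acid before the carbanion step.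

Step 16
Reactants: 24 lactone sulfone
Product: 25 (2R,4Z,6R,7R,8R,10R)-7-(3-{[tert-butyl(dimethyl)silyl]oxy}prop-1-en-2-yl)-8-hydroxy-4,10-dimethyl-2-(phenylsulfonyl)-6,10-bis[(triethylsilyl)oxy]cyclodec-4-en-1-one
Conditions: LiN(SiMe3)2 (3.5 equiv), THF, 0 °C, 24 added over 8 h (final 1 mM); then AcOH, −78 °C
Reagents that add atoms: none
Why: The base reversibly removes a proton from C2, the only carbon acid, since the lactone has no α-hydrogen at the fully substituted C10. The α-sulfonyl carbanion adds to the lactone carbonyl C1 to give a bicyclic tetrahedral alkoxide, which collapses by expelling O8, so the five-membered ring opens as the ten-membered ring closes. The β-keto sulfone is far more acidic than the starting sulfone and is deprotonated at once by the excess base; this enolate is the thermodynamic sink that pulls the unfavourable pre-equilibria forward and protects C1 from the C8 alkoxide and from a second carbanion. The closest known reaction type is the Claisen-type acylation of α-sulfonyl carbanions by esters and lactones to β-keto sulfones, including ring-forming cases. The ring closes by 10-exo-trig attack on the carbonyl, in effect an acyl-transfer expansion of the lactone. The new C2 stereocentre is fixed only when the enolate is protonated in the quench, under the influence of the ring conformation; it is not needed and is removed in step 18. The selectivity required is cyclisation over intermolecular acylation, secured by slow addition into excess base at high dilution and by the Z alkene and the lactone ring, which shorten and pre-organise the chain. The lithium counter-ion and the cold acidic quench are chosen to restrain silyl migration to the freed C8 alkoxide.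

Step 17
Reactants: 25 hydroxy β-keto sulfone
Product: 26 (2R,4Z,6R,7R,8R,10R)-7-(3-{[tert-butyl(dimethyl)silyl]oxy}prop-1-en-2-yl)-4,10-dimethyl-8-(3-methylbutanoyloxy)-2-(phenylsulfonyl)-6,10-bis[(triethylsilyl)oxy]cyclodec-4-en-1-one
Conditions: isovaleric anhydride, DMAP, pyridine, CH2Cl2, 0 °C to rt
Reagents that add atoms: 3-methylbutanoic anhydride, CC(C)CC(=O)OC(=O)CC(C)C
Why: DMAP-catalysed acylation of the only free hydroxyl; the weak base pyridine is chosen so that the β-keto sulfone is not converted into its enol ester.

Step 18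
Reactants: 26 isovalerate β-keto sulfone
Product: 27 (4Z,6R,7R,8R,10R)-7-(3-{[tert-butyl(dimethyl)silyl]oxy}prop-1-en-2-yl)-4,10-dimethyl-8-(3-methylbutanoyloxy)-6,10-bis[(triethylsilyl)oxy]cyclodec-4-en-1-one
Conditions: Bu3SnH, AIBN, toluene, 90 °C
Reagents that add atoms: none
Why: Radical reductive desulfonylation of a β-keto sulfone: the stannyl radical cleaves the C2–S bond to an α-keto radical, which abstracts hydrogen; the ester, the silyl ethers and the α-silyloxy ketone are not touched by this reagent, and the transient C2 centre disappears.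

Step 19
Reactants: 27 silylated keto ester
Product: 28 (4Z,6R,7S,8R,10R)-6,10-dihydroxy-7-(3-hydroxyprop-1-en-2-yl)-4,10-dimethyl-8-(3-methylbutanoyloxy)cyclodec-4-en-1-one
Conditions: HF·pyridine, pyridine, THF, 0 °C to rt
Reagents that add atoms: none
Why: Global desilylation with buffered fluoride; the slightly acidic medium avoids the basic conditions that would favour ester migration from O8 or rearrangement of the α-ketol.

Step 20
Reactants: 28 triol ester
Product: 31 (3aR,4R,6R,10Z,11aR)-6-hydroxy-6,10-dimethyl-3-methylidene-2,7-dioxo-2,3,3a,4,5,6,7,8,9,11a-decahydrocyclodeca[b]furan-4-yl 3-methylbutanoate, via hydroxy enal 29 (not isolated), via lactol 30 (not isolated)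
Conditions: TEMPO (20 mol%), PhI(OAc)2 (3 equiv), CH2Cl2, rt
Reagents that add atoms: none
Why: Oxoammonium-mediated oxidative lactonisation: the primary allylic alcohol is oxidised first, the enal is trapped by the C6 hydroxyl as a lactol, and the lactol is oxidised to the α-methylene lactone; the tertiary C10 hydroxyl is inert, and trapping removes the C6 hydroxyl from further oxidation.

## Compound list

1 | 4-methyl-5,6-dihydro-2H-pyran-2-one | CC1=CC(=O)OCC1 | starting material
2 | (2Z)-5-hydroxy-N-methoxy-N,3-dimethylpent-2-enamide | CON(C)C(=O)/C=C(/C)CCO | intermediate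
3 | benzenethiol (thiophenol) | Sc1ccccc1 | starting material
4 | (2Z)-N-methoxy-N,3-dimethyl-5-(phenylsulfanyl)pent-2-enamide | CON(C)C(=O)/C=C(/C)CCSc1ccccc1 | intermediate
5 | (2Z)-N-methoxy-N,3-dimethyl-5-(phenylsulfonyl)pent-2-enamide | CON(C)C(=O)/C=C(/C)CCS(=O)(=O)c1ccccc1 | intermediate
6 | (2Z)-3-methyl-5-(phenylsulfonyl)pent-2-enal | O=C/C=C(/C)CCS(=O)(=O)c1ccccc1 | intermediate
7 | monomethyl itaconate (4-methoxy-2-methylidene-4-oxobutanoic acid) | C=C(CC(=O)OC)C(=O)O | starting material
8 | methyl 3-(hydroxymethyl)but-3-enoate | C=C(CO)CC(=O)OC | intermediate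
9 | methyl 3-({[tert-butyl(dimethyl)silyl]oxy}methyl)but-3-enoate | C=C(CO[Si](C)(C)C(C)(C)C)CC(=O)OC | intermediate
10 | 3-({[tert-butyl(dimethyl)silyl]oxy}methyl)but-3-enoic acid | C=C(CO[Si](C)(C)C(C)(C)C)CC(=O)O | intermediate
11 | 3-({[tert-butyl(dimethyl)silyl]oxy}methyl)but-3-enoic 2,2-dimethylpropanoic anhydride | C=C(CO[Si](C)(C)C(C)(C)C)CC(=O)OC(=O)C(C)(C)C | intermediate (not isolated)
12 | (4S)-4-benzyl-3-[3-({[tert-butyl(dimethyl)silyl]oxy}methyl)but-3-enoyl]-1,3-oxazolidin-2-one | C=C(CO[Si](C)(C)C(C)(C)C)CC(=O)N1C(=O)OC[C@@H]1Cc1ccccc1 | intermediate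
13 | dibutylboron Z-enolate of 12, (4S)-4-benzyl-3-[(1Z)-1-[(dibutylboranyl)oxy]-3-({[tert-butyl(dimethyl)silyl]oxy}methyl)buta-1,3-dien-1-yl]-1,3-oxazolidin-2-one | C=C(CO[Si](C)(C)C(C)(C)C)/C=C(\OB(CCCC)CCCC)N1C(=O)OC[C@@H]1Cc1ccccc1 | intermediate (not isolated)
14 | (4S)-4-benzyl-3-[(2S,3R,4Z)-2-(3-{[tert-butyl(dimethyl)silyl]oxy}prop-1-en-2-yl)-3-hydroxy-5-methyl-7-(phenylsulfonyl)hept-4-enoyl]-1,3-oxazolidin-2-one | O=C(N1C(=O)OC[C@@H]1Cc1ccccc1)[C@@H](C(=C)CO[Si](C)(C)C(C)(C)C)[C@H](O)/C=C(/C)CCS(=O)(=O)c1ccccc1 | intermediate
15 | (2S,3R,4Z)-2-(3-{[tert-butyl(dimethyl)silyl]oxy}prop-1-en-2-yl)-3-hydroxy-N-methoxy-N,5-dimethyl-7-(phenylsulfonyl)hept-4-enamide | CON(C)C(=O)[C@@H](C(=C)CO[Si](C)(C)C(C)(C)C)[C@H](O)/C=C(/C)CCS(=O)(=O)c1ccccc1 | intermediate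
16 | (3S,4R,5Z)-3-(3-{[tert-butyl(dimethyl)silyl]oxy}prop-1-en-2-yl)-4-hydroxy-6-methyl-8-(phenylsulfonyl)oct-5-en-2-one | CC(=O)[C@@H](C(=C)CO[Si](C)(C)C(C)(C)C)[C@H](O)/C=C(/C)CCS(=O)(=O)c1ccccc1 | intermediate
17 | (3S,4R,5Z)-3-(3-{[tert-butyl(dimethyl)silyl]oxy}prop-1-en-2-yl)-6-methyl-8-(phenylsulfonyl)-4-[(trimethylsilyl)oxy]oct-5-en-2-one | CC(=O)[C@@H](C(=C)CO[Si](C)(C)C(C)(C)C)[C@H](O[Si](C)(C)C)/C=C(/C)CCS(=O)(=O)c1ccccc1 | intermediate (not isolated)
18 | (3S,4R,5Z)-3-(3-{[tert-butyl(dimethyl)silyl]oxy}prop-1-en-2-yl)-6-methyl-8-(phenylsulfonyl)-2,4-bis[(trimethylsilyl)oxy]octa-1,5-diene | C=C(O[Si](C)(C)C)[C@@H](C(=C)CO[Si](C)(C)C(C)(C)C)[C@H](O[Si](C)(C)C)/C=C(/C)CCS(=O)(=O)c1ccccc1 | intermediate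
19 | methyl pyruvate | CC(=O)C(=O)OC | starting material
20 | methyl (2R,5S,6R,7Z)-5-(3-{[tert-butyl(dimethyl)silyl]oxy}prop-1-en-2-yl)-2,8-dimethyl-4-oxo-10-(phenylsulfonyl)-2,6-bis[(trimethylsilyl)oxy]dec-7-enoate | COC(=O)[C@](C)(O[Si](C)(C)C)CC(=O)[C@@H](C(=C)CO[Si](C)(C)C(C)(C)C)[C@H](O[Si](C)(C)C)/C=C(/C)CCS(=O)(=O)c1ccccc1 | intermediate (not isolated)
21 | methyl (2R,5S,6R,7Z)-5-(3-{[tert-butyl(dimethyl)silyl]oxy}prop-1-en-2-yl)-2,6-dihydroxy-2,8-dimethyl-4-oxo-10-(phenylsulfonyl)dec-7-enoate | COC(=O)[C@](C)(O)CC(=O)[C@@H](C(=C)CO[Si](C)(C)C(C)(C)C)[C@H](O)/C=C(/C)CCS(=O)(=O)c1ccccc1 | intermediate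
22 | methyl (2R,4R,5R,6R,7Z)-5-(3-{[tert-butyl(dimethyl)silyl]oxy}prop-1-en-2-yl)-2,4,6-trihydroxy-2,8-dimethyl-10-(phenylsulfonyl)dec-7-enoate | COC(=O)[C@](C)(O)C[C@@H](O)[C@@H](C(=C)CO[Si](C)(C)C(C)(C)C)[C@H](O)/C=C(/C)CCS(=O)(=O)c1ccccc1 | intermediate (not isolated)
23 | (3R,5R)-5-[(3S,4R,5Z)-2-({[tert-butyl(dimethyl)silyl]oxy}methyl)-4-hydroxy-6-methyl-8-(phenylsulfonyl)octa-1,5-dien-3-yl]-3-hydroxy-3-methyloxolan-2-one | O=C1O[C@H](C[C@@]1(C)O)[C@@H](C(=C)CO[Si](C)(C)C(C)(C)C)[C@H](O)/C=C(/C)CCS(=O)(=O)c1ccccc1 | intermediate
24 | (3R,5R)-5-[(3R,4R,5Z)-2-({[tert-butyl(dimethyl)silyl]oxy}methyl)-6-methyl-8-(phenylsulfonyl)-4-[(triethylsilyl)oxy]octa-1,5-dien-3-yl]-3-methyl-3-[(triethylsilyl)oxy]oxolan-2-one | O=C1O[C@H](C[C@@]1(C)O[Si](CC)(CC)CC)[C@@H](C(=C)CO[Si](C)(C)C(C)(C)C)[C@H](O[Si](CC)(CC)CC)/C=C(/C)CCS(=O)(=O)c1ccccc1 | intermediate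
25 | (2R,4Z,6R,7R,8R,10R)-7-(3-{[tert-butyl(dimethyl)silyl]oxy}prop-1-en-2-yl)-8-hydroxy-4,10-dimethyl-2-(phenylsulfonyl)-6,10-bis[(triethylsilyl)oxy]cyclodec-4-en-1-one | C=C(CO[Si](C)(C)C(C)(C)C)[C@H]1[C@H](O[Si](CC)(CC)CC)/C=C(/C)C[C@@H](S(=O)(=O)c2ccccc2)C(=O)[C@](C)(O[Si](CC)(CC)CC)C[C@H]1O | intermediate
26 | (2R,4Z,6R,7R,8R,10R)-7-(3-{[tert-butyl(dimethyl)silyl]oxy}prop-1-en-2-yl)-4,10-dimethyl-8-(3-methylbutanoyloxy)-2-(phenylsulfonyl)-6,10-bis[(triethylsilyl)oxy]cyclodec-4-en-1-one | C=C(CO[Si](C)(C)C(C)(C)C)[C@H]1[C@H](O[Si](CC)(CC)CC)/C=C(/C)C[C@@H](S(=O)(=O)c2ccccc2)C(=O)[C@](C)(O[Si](CC)(CC)CC)C[C@H]1OC(=O)CC(C)C | intermediate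
27 | (4Z,6R,7R,8R,10R)-7-(3-{[tert-butyl(dimethyl)silyl]oxy}prop-1-en-2-yl)-4,10-dimethyl-8-(3-methylbutanoyloxy)-6,10-bis[(triethylsilyl)oxy]cyclodec-4-en-1-one | C=C(CO[Si](C)(C)C(C)(C)C)[C@H]1[C@H](O[Si](CC)(CC)CC)/C=C(/C)CCC(=O)[C@](C)(O[Si](CC)(CC)CC)C[C@H]1OC(=O)CC(C)C | intermediate
28 | (4Z,6R,7S,8R,10R)-6,10-dihydroxy-7-(3-hydroxyprop-1-en-2-yl)-4,10-dimethyl-8-(3-methylbutanoyloxy)cyclodec-4-en-1-one | C=C(CO)[C@H]1[C@H](O)/C=C(/C)CCC(=O)[C@](C)(O)C[C@H]1OC(=O)CC(C)C | intermediate
29 | (4Z,6R,7S,8R,10R)-6,10-dihydroxy-4,10-dimethyl-8-(3-methylbutanoyloxy)-7-(3-oxoprop-1-en-2-yl)cyclodec-4-en-1-one | C=C(C=O)[C@H]1[C@H](O)/C=C(/C)CCC(=O)[C@](C)(O)C[C@H]1OC(=O)CC(C)C | intermediate (not isolated)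
30 | (3aR,4R,6R,10Z,11aR)-2,6-dihydroxy-6,10-dimethyl-3-methylidene-7-oxo-2,3,3a,4,5,6,7,8,9,11a-decahydrocyclodeca[b]furan-4-yl 3-methylbutanoate (either C2 lactol epimer) | C=C1C(O)O[C@@H]2/C=C(/C)CCC(=O)[C@](C)(O)C[C@@H](OC(=O)CC(C)C)[C@@H]12 | intermediate (not isolated)
31 | (3aR,4R,6R,10Z,11aR)-6-hydroxy-6,10-dimethyl-3-methylidene-2,7-dioxo-2,3,3a,4,5,6,7,8,9,11a-decahydrocyclodeca[b]furan-4-yl 3-methylbutanoate | C=C1C(=O)O[C@@H]2/C=C(/C)CCC(=O)[C@](C)(O)C[C@@H](OC(=O)CC(C)C)[C@@H]12 | target

## Step count and least certain steps

Total step count: 20. Longest linear sequence: 16 steps (steps 1–4 or 5–8, then 9–20).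

Step 16 (key step). The likeliest failure is intermolecular acylation outrunning the entropically costly closure of the medium ring, because only a small fraction of the sulfone is deprotonated at any moment and every molecule carries an electrophilic lactone. A second risk is migration of a silyl group from O6 or O10 to the freed C8 alkoxide if the mixture is held warm. Fallback: change the acyl donor to an aldehyde. Setting out from 24, i-Bu2AlH at −78 °C gives the lactol F1. With excess LiN(SiMe3)2 at the same dilution, the lactol alkoxide opens to the C1 aldehyde, which the C2 carbanion attacks in a sulfone–aldehyde addition that is faster than acyl substitution, to give the ring diol F2. Acylation of the less hindered C8 hydroxyl with isovaleric anhydride gives the C1 carbinol ester F3, and Dess–Martin oxidation of the C1 carbinol returns to the route at 26.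

Step 12. Deprotonation may occur at the doubly activated C7 methine instead of the C9 methyl, which would scramble C7 and give a conjugated dienol ether. Fallback: make the enol ether by reduction instead of deprotonation. Setting out from 15, silylation (TMSCl, imidazole) gives the C6 trimethylsilyl ether F4. Bromomethyllithium made in the flask (CH2Br2, MeLi·LiBr, −78 °C) converts the Weinreb amide into the bromomethyl ketone F5. Zn with TMSCl then gives the terminal enol ether regiospecifically, returning at 18.

Step 14. Facial selectivity may erode if hydride delivery from the tertiary C10 hydroxyl, whose chair has no clear preference between axial methyl and axial ester, competes with delivery from C6; lactonisation may also be incomplete. Fallback: an Evans–Tishchenko reduction, in which only the secondary hydroxyl can form the hemiacetal that carries the hydride. Setting out from 21, SmI2 (cat.) and benzaldehyde in THF at −10 °C should give the 6,8-anti C6 benzoate F6. K2CO3 in MeOH removes the benzoate to give 22, which lactonises as in step 14 and returns at 23.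

Step 17. Acylation of the C8 hydroxyl may be slow because it sits between the C7 branch and the neopentyl-like C9, and it may lose out to enol acylation of the acidic β-keto sulfone. Fallback: reverse the order of events. Setting out from 25, Bu3SnH and AIBN remove the sulfonyl group first to give the hydroxy ketone F7, which has no acidic methine. Acylation with isovaleric anhydride and DMAP then returns to the route at 27.

Step 20. Oxidation may start at the secondary allylic C6 hydroxyl before the lactol has formed, or may stall at the lactol. Fallback: a chlorite route in which the second oxidant cannot touch a secondary alcohol. Setting out from 28, one equivalent of PhI(OAc)2 with TEMPO takes the material only to the aldehyde level (29 and 30). NaClO2 with NaH2PO4 and 2-methylbut-2-ene oxidises the open aldehyde form to the hydroxy acid F8, which closes to the lactone on mild acid treatment and returns at 31.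

## Further compounds

F1 | step 16 | (3R,5R)-5-[(3R,4R,5Z)-2-({[tert-butyl(dimethyl)silyl]oxy}methyl)-6-methyl-8-(phenylsulfonyl)-4-[(triethylsilyl)oxy]octa-1,5-dien-3-yl]-3-methyl-3-[(triethylsilyl)oxy]oxolan-2-ol (lactol of 24) | OC1O[C@H](C[C@@]1(C)O[Si](CC)(CC)CC)[C@@H](C(=C)CO[Si](C)(C)C(C)(C)C)[C@H](O[Si](CC)(CC)CC)/C=C(/C)CCS(=O)(=O)c1ccccc1
F2 | step 16 | (4Z,6R,7R,8R,10R)-7-(3-{[tert-butyl(dimethyl)silyl]oxy}prop-1-en-2-yl)-4,10-dimethyl-2-(phenylsulfonyl)-6,10-bis[(triethylsilyl)oxy]cyclodec-4-ene-1,8-diol (C1 and C2 epimers) | C=C(CO[Si](C)(C)C(C)(C)C)[C@H]1[C@H](O[Si](CC)(CC)CC)/C=C(/C)CC(S(=O)(=O)c2ccccc2)C(O)[C@](C)(O[Si](CC)(CC)CC)C[C@H]1O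
F3 | step 16 | 8-O-(3-methylbutanoyl) derivative of F2 with free C1 hydroxyl | C=C(CO[Si](C)(C)C(C)(C)C)[C@H]1[C@H](O[Si](CC)(CC)CC)/C=C(/C)CC(S(=O)(=O)c2ccccc2)C(O)[C@](C)(O[Si](CC)(CC)CC)C[C@H]1OC(=O)CC(C)C
F4 | step 12 | (2S,3R,4Z)-2-(3-{[tert-butyl(dimethyl)silyl]oxy}prop-1-en-2-yl)-N-methoxy-N,5-dimethyl-7-(phenylsulfonyl)-3-[(trimethylsilyl)oxy]hept-4-enamide | CON(C)C(=O)[C@@H](C(=C)CO[Si](C)(C)C(C)(C)C)[C@H](O[Si](C)(C)C)/C=C(/C)CCS(=O)(=O)c1ccccc1
F5 | step 12 | (3S,4R,5Z)-1-bromo-3-(3-{[tert-butyl(dimethyl)silyl]oxy}prop-1-en-2-yl)-6-methyl-8-(phenylsulfonyl)-4-[(trimethylsilyl)oxy]oct-5-en-2-one | BrCC(=O)[C@@H](C(=C)CO[Si](C)(C)C(C)(C)C)[C@H](O[Si](C)(C)C)/C=C(/C)CCS(=O)(=O)c1ccccc1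
F6 | step 14 | methyl (2R,4R,5R,6R,7Z)-6-(benzoyloxy)-5-(3-{[tert-butyl(dimethyl)silyl]oxy}prop-1-en-2-yl)-2,4-dihydroxy-2,8-dimethyl-10-(phenylsulfonyl)dec-7-enoate | COC(=O)[C@](C)(O)C[C@@H](O)[C@@H](C(=C)CO[Si](C)(C)C(C)(C)C)[C@H](OC(=O)c1ccccc1)/C=C(/C)CCS(=O)(=O)c1ccccc1
F7 | step 17 | (4Z,6R,7R,8R,10R)-7-(3-{[tert-butyl(dimethyl)silyl]oxy}prop-1-en-2-yl)-8-hydroxy-4,10-dimethyl-6,10-bis[(triethylsilyl)oxy]cyclodec-4-en-1-one | C=C(CO[Si](C)(C)C(C)(C)C)[C@H]1[C@H](O[Si](CC)(CC)CC)/C=C(/C)CCC(=O)[C@](C)(O[Si](CC)(CC)CC)C[C@H]1O
F8 | step 20 | 2-[(4Z,6R,7S,8R,10R)-6,10-dihydroxy-4,10-dimethyl-8-(3-methylbutanoyloxy)-1-oxocyclodec-4-en-7-yl]prop-2-enoic acid (germacrane locants) | C=C(C(=O)O)[C@H]1[C@H](O)/C=C(/C)CCC(=O)[C@](C)(O)C[C@H]1OC(=O)CC(C)C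
A1 | alternative 1 | seco Z alkenyl iodide with C1 cyclopropanol, closed lactone and phenylthiomethyl-masked methylene | O=C1O[C@H](/C=C(/C)I)[C@@H]([C@H](OC(=O)CC(C)C)C[C@@](C)(O[Si](CC)(CC)CC)C2(O)CC2)[C@@H]1CSc1ccccc1
A2 | alternative 1 | ten-membered keto lactone with masked methylene | O=C1O[C@@H]2/C=C(/C)CCC(=O)[C@](C)(O[Si](CC)(CC)CC)C[C@@H](OC(=O)CC(C)C)[C@H]2[C@@H]1CSc1ccccc1
A3 | alternative 2 | cis-1-vinyl-2-isopropenylcyclohexan-1-ol carrying the C6, C7 and C8 substituents | C=C[C@@]1(O)C[C@@H](OCc2ccc(OC)cc2)[C@@H](C(=C)CO[Si](C)(C)C(C)(C)C)[C@H](O[Si](C)(C)C(C)(C)C)[C@H]1C(C)=C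
A4 | alternative 2 | Z-cyclodec-5-enone with C10 ketone and C1 hydroxyl | O=C1C[C@@H](OCc2ccc(OC)cc2)[C@@H](C(=C)CO[Si](C)(C)C(C)(C)C)[C@H](O[Si](C)(C)C(C)(C)C)/C=C(/C)CC[C@@H]1O
A5 | alternative 3 | seco C1 aldehyde with C10 methyl ketone | CC(=O)C[C@@H](OC(=O)CC(C)C)[C@@H](C(=C)CO[Si](C)(C)C(C)(C)C)[C@H](O[Si](C)(C)C(C)(C)C)/C=C(/C)CCC=O
A6 | alternative 3 | ten-membered α-hydroxy ketone with open lactone carbons | C=C(CO[Si](C)(C)C(C)(C)C)[C@H]1[C@H](O[Si](C)(C)C(C)(C)C)/C=C(/C)CCC(=O)[C@](C)(O)C[C@H]1OC(=O)CC(C)C
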